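The number I carried was 1.22. In the zeta flask at 15.0 h, target stood at 15.3% of the charge and side product at 12.5%, so the two routes had averaged 0.0102 h⁻¹ and 0.00833 h⁻¹. Their ratio, target made per side product made, I called s, the selectivity factor.

| flask | starting material | partner | catalyst | remark | time |
|---|---|---|---|---|---|
| zeta | 0.050 M | 0.075 M | 0.25 mM | run made earlier |  |
| epsilon | 0.050 M | 0.075 M | 0.12 mM | run made earlier |  |
| alpha | 0.050 M | 0.075 M | 0.50 mM | run made earlier |  |
| beta | 0.050 M | 0.11 M | 0.25 mM | run made earlier |  |
| autumn | 0.050 M (fed, over 15 h) | 0.0750 M | 0.25 mM | all else is in the flask from the start; the feed brings no volume worth counting | 25 h |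
| noon | 0.050 M | 0.0750 M | 0.25 mM | everything together at the start | 25 h |
| dawn | 0.050 M | 0.0750 M (fed, over 15 h) | 0.25 mM | all else is in the flask from the start; the feed brings no volume worth counting | 25 h |
| winter | 0.050 M (in portions, 3, over 15 h) | 0.0750 M | 0.25 mM | first portion at the start, last at 15 h | 25 h |

| run | time / h | side product / % | target / % |
|---|---|---|---|
| zeta | 1.33 | 0 | 0 |
| zeta | 2.00 | 0 | 0.8 |
| zeta | 3.00 | 0.9 | 0.9 |
| zeta | 5.00 | 1.5 | 3.5 |
| zeta | 10.0 | 6.7 | 8.0 |
| zeta | 15.0 | 12.5 | 15.3 |
| epsilon | 1.00 | 1.2 | 0 |
| epsilon | 3.00 | 0.4 | 1.4 |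
| epsilon | 5.00 | 1.1 | 0 |
| epsilon | 8.00 | 2.5 | 3.2 |
| epsilon | 12.0 | 5.0 | 4.0 |
| epsilon | 15.0 | 6.2 | 5.0 |
| alpha | 1.00 | 0.7 | 1.0 |
| alpha | 3.00 | 1.0 | 3.8 |
| alpha | 5.00 | 3.3 | 9.4 |
| alpha | 8.00 | 7.5 | 18.2 |
| alpha | 12.0 | 11.1 | 30.3 |
| alpha | 15.0 | 12.0 | 35.1 |
| beta | 3.00 | 0 | 3.7 |
| beta | 6.00 | 2.5 | 5.4 |
| beta | 10.0 | 6.5 | 13.9 |
| beta | 12.0 | 7.2 | 16.4 |
| beta | 15.0 | 10.9 | 19.6 |

(readings scatter by 1 percentage point)

* which flask leads in amount of side product, in percent of the starting material charged ("all alike" within 1.5 percentage points) (autumn / noon / dawn / winter / all alike)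
* how much side product is there at the end, in percent of the starting material charged: autumn
* how much side product is there at the end, in percent of the starting material charged: noon
* how much side product is there at the end, in percent of the starting material charged: dawn
* how much side product is there at the end, in percent of the starting material charged: winter

Both routes draw on one charge, so I compared s between runs in decimal logarithms, each change in log s beside the change in the log of the setting moved:

alpha over epsilon: 0.560 in log s, 0.620 in log catalyst

beta over zeta: 0.167 in log s, 0.166 in log partner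

As read, with their scatter, s went about as catalyst times partner. The side share of the two products together is then one over one plus s:

noon: 0.450

dawn, during the feed: partner averages half its charge, so s is 0.610 and the share 0.621

So I put dawn ahead of noon. In autumn and winter s stays as in noon, but starting material enters on average 7.50 h late, so I put both behind noon.

The forecast, which also gave amounts, named dawn with “Feeding partner slows the target route”, at 14% for autumn, 19% for noon, 21% for dawn and 13.5% for winter.

The flasks gave autumn 12.8%, noon 19.8%, dawn 21.5% and winter 12.7%, so dawn leads.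

    partner + catalyst + intermediate → catalyst + target (k = 2090 M⁻² h⁻¹)
    intermediate → side product (k = 0.0258 h⁻¹)
    starting material + catalyst → catalyst + intermediate (k = 267 M⁻¹ h⁻¹)

The winter flask had not come to rest at 25.0 h: starting material stood at 33.7% and intermediate at 35.4% of the charge, with side product at 12.7%. At 250 h, starting material and intermediate are both at 0%, and side product reaches 45.1% beside target at 54.9%. Dawn reaches 47.3% by then, so its lead over winter shrinks to 2.2 percentage points.

For the neighbour, winter with partner at 0.030 M, s scales to 0.490, a side share of 0.671. Computed, that flask holds side product 14.6% and target 8.27%, a share of 0.638.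

The runs are simulated from invented constants; scatter was added.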